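## Structural features

The target is a (2S)-flavan: benzo ring A (C4a, C5–C8, C8a), dihydropyran ring C (O1, C2, C3, C4) and phenyl ring B on C2. Its C8 carries a two-carbon chain (Cα on C8, then Cβ) that ends at C1″ of a pentasubstituted phenol, ring D. Ring D runs C1″ (CβH2), C2″ (OMe), C3″ (Me), C4″ (OMe), C5″ (H), C6″ (OH): three oxygens in a 1,3,5 array, of which only the one ortho to the chain is free. C2 is the only stereocentre, an isolated benzylic aryl ether with no neighbour to relay from; it is open to hydrogenolysis and to ionisation by strong acid. C8 lies between O1 and the C7 methoxy group and is electronically almost the twin of C6, so any substitution of a finished 5,7-dimethoxyflavan has a C6/C8 problem. Both arenes are very electron-rich, so C6–H, C5″–H and the free phenol are exposed to electrophiles and oxidants. The real difficulty is therefore ring D: a fully differentiated phloroglucinol pattern that has to be attached through Cβ to the crowded C8. The key step exploits that C6″(OH)–C1″(CβH2) is a carboxyl carbon and its α-carbon in disguise, and that C2″(OMe)–C3″(Me) and C4″(OMe)–C5″(H) are the two carbons of 1-methoxypropyne and of methoxyethyne. Ring D is thus three two-carbon units, which a cyclobutenone benzannulation joins so that the only free OH arises at C6″.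

## Logic of the disconnections

**25 ⇒ 20 + 15.** The bonds cut are C5″–C6″ and C3″–C4″ of ring D; C6″–C1″ is opened and closed again within the same step. In one sentence, ring D is created in the last step by the thermal benzannulation of cyclobutenone 20 with 15. Cutting here removes the whole of ring D, needs no protecting group because the ketene oxygen becomes the single free OH, and leaves the OH/OMe/Me/H pattern to the polarity of a ketene–ynol ether cycloaddition. The gain is from a hexa-oxygenated bis-arene to a flavan with a four-carbon side chain. The forward step demands that 20 opens thermally, that the [2+2] is regiospecific, and that C4 of 20 carries one hydrogen for the final tautomerisation.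

**20 ⇒ 12 + 17.** The bonds cut are C1″–C2″ and the transannular C6″–C3″ bond of the four-membered ring, which is temporary. The reason is that the carboxyl carbon and α-carbon of 12 are exactly C6″ and C1″, so the ketene derived from 12 places them in the ring. The gain is a plain carboxylic acid and a four-atom ynol ether. The demand is that the aldoketene is captured by 17 faster than it dimerises.

**12 ⇒ 11 ⇒ 9 + 10.** The bond cut is Cβ–C1″, formed as a C=C by cross-metathesis and then saturated. The allyl group of 9 supplies Cα and Cβ and loses its terminal carbon as ethene; 10 supplies C1″ and C6″. The demand is metathesis without migration of the allyl double bond, and hydrogenation that spares the C2–O1 bond.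

**9 ⇒ 8.** The bond cut is O1–C2, closed by SN2 displacement at the carbinol with inversion. The stereochemical problem becomes the reduction of an aryl ketone. The demand is clean inversion without ionisation at the benzylic carbon.

**8 ⇒ 7.** The bond cut is C8–Cα. A [3,3] shift moves the allyl group from the oxygen that becomes O1 to the only ortho carbon bearing hydrogen, which is C8, so the C6/C8 problem does not arise. The demand is that the carbinol survives the thermal conditions.

**7 ⇒ 5 ⇒ 3 + 4, and 3 ⇒ 1 + 2.** The bond cut is C3–C4, made as the enone C=C by aldol condensation; the C2 carbinol comes from the ketone. The gain is three commercial compounds. The demand is that one chiral transfer-hydrogenation catalyst reduces the C=C and the C=O, gives the R carbinol, and leaves the allyl ether alone.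

**17 ⇒ 15 ⇒ 13.** The bond cut in 17 is C3″–CH3, made by C-methylation of the acetylide of 15. Ynol ether 15 in turn comes from the chloroacetal 13 by double elimination. One preparation of 15 thus serves both the benzannulation and, after methylation, the cyclobutenone synthesis. The demand is that the volatile 15 is handled cold and without acid.

## Other disconnections considered

**Alternative 1:** the first plan that comes to mind. The cut is C8–Cα, between two finished arenes. The forward key step is a Sonogashira coupling of (2S)-8-iodo-5,7-dimethoxyflavan A1 with the ring D arylalkyne A2, carrying the phenol as a benzyl ether, to give diarylalkyne A3. Hydrogenation and hydrogenolysis would then give the target. The chosen plan is preferred on four grounds: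
- A1 requires halogenation of a 5,7-dimethoxyflavan in which C6 and C8 are both flanked by two oxygens, so a regioisomer problem is expected on electronic grounds.
- A2 requires a ring D in which one of three oxygens is set apart by a protecting group, reached by protection, halogenation, alkynylation and desilylation.
- The coupling joins two di-ortho-substituted, electron-rich partners, where oxidative addition to zerovalent palladium is slow and alkyne homocoupling competes.
- The last step must cleave a benzyl ether without cleaving O1–C2, and the step count is about thirteen with a protecting group, against eleven with none.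

**Alternative 2:** the cut is O1–C2 and C3–C4, so ring C is closed last. The forward key step is a hetero-Diels–Alder reaction of styrene with ortho-quinone methide A5, generated from salicyl alcohol A4, which already holds ring D and the chain. The chosen plan is preferred because styrene is an unactivated dienophile without a binding site for a chiral catalyst, so C2 would be formed racemic or would need resolution. In addition, A4 still contains the whole ring D and the C8 chain, so the hardest part of the target is left to conventional arene chemistry. Its two free phenols also make the generation of A5 less selective.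

**Alternative 3:** the cut is C6″–C1″ and C2″–C3″, the same benzannulation with the roles inverted. The forward key step is the reaction of flavan-bound ynol ether A6 with the simple cyclobutenone A7. The chosen plan is preferred on three grounds:
- A6 needs an SN2 alkylation of metallated 15 by the 2-arylethyl iodide A8, reached from 9 by cleavage, reduction and iodination, and open to E2 elimination.
- A7 needs a dichloroketene cycloaddition to 17 and reductive dechlorination of A9.
- The count rises to about fourteen steps, and a cyclobutenone without a C4 substituent should open less readily than 20.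

Key step: step 11

Assumption: 3,5-dimethoxy-4-methylphenol, needed only in the fallback to step 11 and in alternative 1, is taken as a purchasable material. In names below, Fl = (2S)-5,7-dimethoxy-2-phenyl-3,4-dihydro-2H-chromen-8-yl.

## Route

Step 1
Reactants: 1 2-hydroxy-4,6-dimethoxybenzaldehyde; 2 allyl bromide (3-bromoprop-1-ene)
Product: 3 2,4-dimethoxy-6-(prop-2-en-1-yloxy)benzaldehyde
Conditions: K2CO3, DMF, 60 °C
Reagents that add atoms: none
Why: Williamson ether synthesis: the phenoxide of 1, the only acidic site, displaces bromide from the allylic halide; the allyl group masks the future O1 and carries Cα and Cβ.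

Step 2
Reactants: 3; 4 acetophenone
Product: 5 (2E)-3-[2,4-dimethoxy-6-(prop-2-en-1-yloxy)phenyl]-1-phenylprop-2-en-1-one
Conditions: KOH (40% aq.), EtOH, 0 °C → rt
Reagents that add atoms: none
Why: Claisen–Schmidt condensation: 3 cannot enolise and, as an ether, is more electrophilic than the phenolate of 1 would be; dehydration of the aldol should give the conjugated E-enone.

Step 3
Reactants: 5
Product: 7 (1R)-3-[2,4-dimethoxy-6-(prop-2-en-1-yloxy)phenyl]-1-phenylpropan-1-ol, via saturated ketone 6 (not isolated)
Conditions: RuCl[(R,R)-TsDPEN](p-cymene) (2 mol %), HCO2H/Et3N (5:2), DMF, 40 °C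
Reagents that add atoms: none
Why: Noyori–Ikariya asymmetric transfer hydrogenation run as a tandem 1,4-/1,2-reduction, the usual course for chalcones with this catalyst class: the polarised C=C is reduced first to 6, then the aryl ketone is reduced through the outer-sphere six-membered transition state. The (R,R)-ligand should deliver hydride to the face that gives the R carbinol, in the same sense as acetophenone to (R)-1-phenylethanol (priorities OH > Ph > CH2 > H). The unpolarised allyl ether C=C is not a substrate for this hydride donor.

Step 4
Reactants: 7
Product: 8 (1R)-3-[2-hydroxy-4,6-dimethoxy-3-(prop-2-en-1-yl)phenyl]-1-phenylpropan-1-ol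
Conditions: N,N-diethylaniline, 190 °C, sealed tube
Reagents that add atoms: none
Why: Aromatic Claisen rearrangement ([3,3]-sigmatropic): of the two ortho carbons only the future C8 bears hydrogen, so rearomatisation should fix the allyl group there and not at the future C6. The basic solvent suppresses acid-catalysed addition of the new phenol to the alkene and ionisation of the carbinol; the stereocentre takes no part.

Step 5
Reactants: 8
Product: 9 (2S)-5,7-dimethoxy-2-phenyl-8-(prop-2-en-1-yl)-3,4-dihydro-2H-chromene
Conditions: PPh3, DIAD, THF, 0 °C → rt
Reagents that add atoms: none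
Why: Intramolecular Mitsunobu etherification: the phenol attacks the oxyphosphonium-activated carbinol in a 6-exo-tet SN2 displacement with inversion, turning the R carbinol into the 2S ether (priorities O > Ph > CH2 > H unchanged). A benzylic carbon stabilised only by an unsubstituted phenyl group has little tendency to ionise, so inversion should be clean.

Step 6
Reactants: 9; 10 acrylic acid
Product: 11 (2E)-4-(Fl)but-2-enoic acid
Conditions: RuCl2(SIMes)(=CH–C6H4-2-OiPr) (second-generation Hoveyda–Grubbs catalyst, 5 mol %), 10 (3 equiv), 1,4-benzoquinone (10 mol %), CH2Cl2, 40 °C
Reagents that add atoms: none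
Why: Olefin cross-metathesis between a terminal allylarene and an excess of the electron-poor acrylic acid should give the cross product selectively as the thermodynamic E isomer, with loss of ethene. Benzoquinone suppresses isomerisation of the allyl group to a propenyl group by ruthenium hydrides.

Step 7
Reactants: 11
Product: 12 4-(Fl)butanoic acid
Conditions: H2 (1 atm), 5% Pd/C, EtOAc, rt, stopped after uptake of 1 equiv of H2
Reagents that add atoms: none
Why: Heterogeneous hydrogenation of a disubstituted conjugated alkene, which at 1 atm in a neutral solvent should be much faster than hydrogenolysis of the benzylic C2–O1 bond; the stereocentre is untouched.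

Step 8
Reactants: 13 2-chloro-1,1-dimethoxyethane
Product: 15 methoxyethyne, via sodium methoxyacetylide 14 (not isolated)
Conditions: NaNH2 (3 equiv), liquid NH3, −33 °C; then cold saturated aqueous NaCl; distil (bp about 23 °C); kept cold, one part neat for step 9 and one part as a toluene solution for step 11
Reagents that add atoms: none
Why: Classical alkoxyacetylene synthesis: the amide base eliminates methanol and then HCl from 13 and deprotonates the alkyne to 14, which is protonated on quenching; the volatile product distils from the aqueous phase.

Step 9
Reactants: 15 methoxyethyne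
Product: 17 1-methoxyprop-1-yne, via lithium methoxyacetylide 16 (not isolated)
Conditions: LiNH2 (1.1 equiv), liquid NH3, −33 °C; then MeI (1.1 equiv), −33 °C; NH3 evaporated, water, distil
Reagents that add atoms: iodomethane, CI
Why: The acetylenic C–H of 15 is far more acidic than ammonia, so LiNH2 should convert it fully into 16. C-Alkylation of an alkali-metal acetylide in liquid ammonia is the classical alkyne homologation, here an SN2 reaction at a methyl halide with no competing elimination.

Step 10
Reactants: 12; 17
Product: 20 4-[2-(Fl)ethyl]-3-methoxy-2-methylcyclobut-2-en-1-one (both epimers at C4 of the four-membered ring), via acid chloride 18 (not isolated), via ketene 19 (not isolated)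
Conditions: 1-chloro-N,N,2-trimethylprop-1-en-1-amine, CH2Cl2, 0 °C → rt; then 17 (4 equiv), Et3N (slow addition), CH2Cl2, rt → 40 °C
Reagents that add atoms: none
Why: The α-chloroenamine converts 12 into 18 under neutral conditions, without HCl or a Vilsmeier-type species that could attack C6. Dehydrochlorination gives aldoketene 19, trapped in a ketene–ynol ether [2+2] cycloaddition in which the nucleophilic C-methyl carbon of 17 bonds to the ketene carbonyl carbon and the O-bearing carbon to the ketene α-carbon; this forms C1″–C2″ and puts the OMe on the future C2″. The new ring stereocentre forms as both epimers, which is immaterial because step 11 erases it.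

Step 11
Reactants: 20; 15
Product: 25 2-{2-[(2S)-5,7-dimethoxy-2-phenyl-3,4-dihydro-2H-chromen-8-yl]ethyl}-3,5-dimethoxy-4-methylphenol, via vinylketene 21 (not isolated), via vinylcyclobutenone 22 (not isolated), via dienylketene 23 (not isolated), via cyclohexadienone 24 (not isolated)
Conditions: 15 (5 equiv), toluene, sealed tube, 90 °C → 130 °C; then KOH, MeOH, rt
Reagents that add atoms: none
Why: Danheiser benzannulation of a cyclobutenone with an alkoxyalkyne, the closest known reaction type, applied here to a 3-alkoxy-4-alkylcyclobutenone. Heating opens 20 by a conrotatory 4π electrocyclic ring opening, the C4 alkyl group rotating outward, to vinylketene 21; release of four-membered ring strain drives the sequence, and the behaviour of squarate-type 2,3-dialkoxycyclobutenones in hot aromatic solvents argues that a 3-alkoxy group does not block this opening. The ketene C=C of 21 then adds 15 in a [2+2] cycloaddition in which the nucleophilic CH carbon of the ynol ether bonds to the ketene carbonyl carbon (C5″–C6″) and the O-bearing carbon to the ketene α-carbon (C4″–C3″), giving 22. Compound 22 opens reversibly (4π; only the rotamer with the alkenyl group inward is productive) to dienylketene 23, which closes ring D by a thermal disrotatory 6π electrocyclisation between C6″ and C1″ to give 24; tautomerisation through the one hydrogen on C1″ then gives the phenol. No stereocentre is created: the epimeric ring carbon of 20 and the sp3 centres of 22 and 24 are erased, and C2 sees only neutral heat. The selectivity needed is the regiochemistry of the [2+2], secured by the polarity of 15, which puts the new OMe at C4″ and leaves the ketene oxygen as the only free OH at C6″; outward rotation of the alkyl group puts hydrogen, not the chain, on the inside of the closing terminus. The ketenes must choose 15 over dimerisation or the arenes, which the excess of volatile 15 secures; 15 has no β-hydrogen and cannot fragment to ketene by a retro-ene path at this temperature. The brief treatment with methanolic KOH returns any phenol that a ketene has O-acylated.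

## Compound list

1 | 2-hydroxy-4,6-dimethoxybenzaldehyde | O=Cc1c(O)cc(OC)cc1OC | starting material
2 | allyl bromide | C=CCBr | starting material
3 | 2,4-dimethoxy-6-(prop-2-en-1-yloxy)benzaldehyde | O=Cc1c(OCC=C)cc(OC)cc1OC | intermediate
4 | acetophenone | CC(=O)c1ccccc1 | starting material
5 | (2E)-3-[2,4-dimethoxy-6-(prop-2-en-1-yloxy)phenyl]-1-phenylprop-2-en-1-one | O=C(/C=C/c1c(OCC=C)cc(OC)cc1OC)c1ccccc1 | intermediate
6 | 3-[2,4-dimethoxy-6-(prop-2-en-1-yloxy)phenyl]-1-phenylpropan-1-one | O=C(CCc1c(OCC=C)cc(OC)cc1OC)c1ccccc1 | intermediate
7 | (1R)-3-[2,4-dimethoxy-6-(prop-2-en-1-yloxy)phenyl]-1-phenylpropan-1-ol | O[C@@H](c1ccccc1)CCc1c(OCC=C)cc(OC)cc1OC | intermediate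
8 | (1R)-3-[2-hydroxy-4,6-dimethoxy-3-(prop-2-en-1-yl)phenyl]-1-phenylpropan-1-ol | O[C@@H](c1ccccc1)CCc1c(O)c(CC=C)c(OC)cc1OC | intermediate
9 | (2S)-5,7-dimethoxy-2-phenyl-8-(prop-2-en-1-yl)-3,4-dihydro-2H-chromene | C=CCc1c(OC)cc(OC)c2c1O[C@H](c1ccccc1)CC2 | intermediate
10 | acrylic acid | C=CC(=O)O | starting material
11 | (2E)-4-(Fl)but-2-enoic acid | OC(=O)/C=C/Cc1c(OC)cc(OC)c2c1O[C@H](c1ccccc1)CC2 | intermediate
12 | 4-(Fl)butanoic acid | OC(=O)CCCc1c(OC)cc(OC)c2c1O[C@H](c1ccccc1)CC2 | intermediate
13 | 2-chloro-1,1-dimethoxyethane | ClCC(OC)OC | starting material
14 | sodium methoxyacetylide | [Na+].[C-]#COC | intermediate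
15 | methoxyethyne | C#COC | intermediate
16 | lithium methoxyacetylide | [Li+].[C-]#COC | intermediate
17 | 1-methoxyprop-1-yne | CC#COC | intermediate
18 | 4-(Fl)butanoyl chloride | ClC(=O)CCCc1c(OC)cc(OC)c2c1O[C@H](c1ccccc1)CC2 | intermediate
19 | 4-(Fl)but-1-en-1-one (aldoketene) | O=C=CCCc1c(OC)cc(OC)c2c1O[C@H](c1ccccc1)CC2 | intermediate
20 | 4-[2-(Fl)ethyl]-3-methoxy-2-methylcyclobut-2-en-1-one (both epimers at the ring CH) | COC1=C(C)C(=O)C1CCc1c(OC)cc(OC)c2c1O[C@H](c1ccccc1)CC2 | intermediate
21 | (3Z)-6-(Fl)-3-methoxy-2-methylhexa-1,3-dien-1-one (vinylketene) | O=C=C(C)/C(OC)=C/CCc1c(OC)cc(OC)c2c1O[C@H](c1ccccc1)CC2 | intermediate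
22 | 4-[(1Z)-4-(Fl)-1-methoxybut-1-en-1-yl]-3-methoxy-4-methylcyclobut-2-en-1-one (both epimers at the quaternary carbon) | O=C1C=C(OC)C1(C)/C(OC)=C/CCc1c(OC)cc(OC)c2c1O[C@H](c1ccccc1)CC2 | intermediate
23 | (3E,5Z)-8-(Fl)-3,5-dimethoxy-4-methylocta-1,3,5-trien-1-one (dienylketene) | O=C=C\C(OC)=C(C)/C(OC)=C/CCc1c(OC)cc(OC)c2c1O[C@H](c1ccccc1)CC2 | intermediate
24 | 6-[2-(Fl)ethyl]-3,5-dimethoxy-4-methylcyclohexa-2,4-dien-1-one (both epimers at C6 of the dienone) | O=C1C=C(OC)C(C)=C(OC)C1CCc1c(OC)cc(OC)c2c1O[C@H](c1ccccc1)CC2 | intermediate
25 | 2-{2-[(2S)-5,7-dimethoxy-2-phenyl-3,4-dihydro-2H-chromen-8-yl]ethyl}-3,5-dimethoxy-4-methylphenol | COc1cc(O)c(CCc2c(OC)cc(OC)c3c2O[C@H](c2ccccc2)CC3)c(OC)c1C | target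

## Step count and least certain steps

Total: 11 steps. Longest linear sequence: 9 steps (steps 1–7, 10 and 11, from 1). Steps 8 and 9 form a two-step branch from 13: step 8 gives 15, which serves step 11 directly and, through step 9, gives 17 for step 10.

**Step 11 (key step).** The most likely failure is that the first electrocyclic opening does not proceed at a tolerable temperature, because the 3-methoxy group stabilises 20 as a vinylogous ester. The ketenes may also be diverted by dimerisation, by O-acylation of the product phenol, or by addition of the phenol to the excess ynol ether. The fallback builds ring D from a finished arene by Friedel–Crafts chemistry; it sets out from 9 and comes back at 25. OsO4 (cat.), NaIO4 and 2,6-lutidine in dioxane/water would cleave the allyl group to (Fl)acetaldehyde F1. F1 would then be added slowly to purchased 3,5-dimethoxy-4-methylphenol, Et3SiH (excess) and CF3CO2H in CH2Cl2 at 0 °C, a reductive Friedel–Crafts alkylation. The two free ring positions of that phenol are equivalent by symmetry and both lie ortho to the OH, so only the substitution pattern of ring D can result. The carbinol first formed would be reduced in place through its benzylic cation, giving 25.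

**Step 10.** The most likely failure is dimerisation of the aldoketene, or its capture by the amine hydrochloride system, before the slower cycloaddition to an internal ynol ether. The fallback generates the same ketene without amine by a Wolff rearrangement; it sets out from 9 and comes back at 20. Hydroboration–oxidation of 9 (9-BBN; then NaOH, H2O2) would give 3-(Fl)propan-1-ol F2. Oxidation (TEMPO, PhI(OAc)2, MeCN/water) would give 3-(Fl)propanoic acid F3. Mixed-anhydride activation and CH2N2 would give 1-diazo-4-(Fl)butan-2-one F4. Irradiation of F4 at 300 nm in the presence of 17 would trigger the Wolff rearrangement to 19 at low stationary concentration, and 19 would be captured as 20.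

**Step 3.** The most likely failure is 1,2-reduction of the electron-rich enone ahead of 1,4-reduction, giving an allylic alcohol that ionises easily; stalling at 6 or reduced facial selectivity are also possible. The fallback uses two dedicated reductions, sets out from 5, comes back at 7 and makes no new compound. Conjugate reduction with [(Ph3P)CuH]6 in toluene would give 6, which is then isolated. Corey–Bakshi–Shibata reduction with the (S)-methyl oxazaborolidine and catecholborane in toluene at −78 °C would give 7; catecholborane is chosen so that the allyl ether is not hydroborated.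

**Step 4.** The most likely failure is thermal dehydration or reversible ionisation of the benzylic carbinol at 190 °C, with loss of material or of enantiomeric purity; migration of the allyl group through the blocked ortho carbon to the para position is a lesser risk. The fallback moves the rearrangement to the achiral aldehyde stage; it sets out from 3 and comes back at 8. Heating 3 in N,N-diethylaniline would give 2-hydroxy-4,6-dimethoxy-3-(prop-2-en-1-yl)benzaldehyde F5. Condensation of F5 with 4 (KOH, EtOH) would give (2E)-3-[2-hydroxy-4,6-dimethoxy-3-(prop-2-en-1-yl)phenyl]-1-phenylprop-2-en-1-one F6. The reduction of step 3, or its fallback, would then give 8 directly.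

## Further compounds

F1 | step 11 | (Fl)acetaldehyde | O=CCc1c(OC)cc(OC)c2c1O[C@H](c1ccccc1)CC2
F2 | step 10 | 3-(Fl)propan-1-ol | OCCCc1c(OC)cc(OC)c2c1O[C@H](c1ccccc1)CC2
F3 | step 10 | 3-(Fl)propanoic acid | OC(=O)CCc1c(OC)cc(OC)c2c1O[C@H](c1ccccc1)CC2
F4 | step 10 | 1-diazo-4-(Fl)butan-2-one | [N-]=[N+]=CC(=O)CCc1c(OC)cc(OC)c2c1O[C@H](c1ccccc1)CC2
F0 | step 3 | none | none
F5 | step 4 | 2-hydroxy-4,6-dimethoxy-3-(prop-2-en-1-yl)benzaldehyde | O=Cc1c(O)c(CC=C)c(OC)cc1OC
F6 | step 4 | (2E)-3-[2-hydroxy-4,6-dimethoxy-3-(prop-2-en-1-yl)phenyl]-1-phenylprop-2-en-1-one | O=C(/C=C/c1c(O)c(CC=C)c(OC)cc1OC)c1ccccc1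
A1 | alternative 1 | (2S)-8-iodo-5,7-dimethoxy-2-phenyl-3,4-dihydro-2H-chromene | Ic1c(OC)cc(OC)c2c1O[C@H](c1ccccc1)CC2
A2 | alternative 1 | 1-(benzyloxy)-2-ethynyl-3,5-dimethoxy-4-methylbenzene | C#Cc1c(OCc2ccccc2)cc(OC)c(C)c1OC
A3 | alternative 1 | (2S)-8-{[2-(benzyloxy)-4,6-dimethoxy-5-methylphenyl]ethynyl}-5,7-dimethoxy-2-phenyl-3,4-dihydro-2H-chromene | COc1cc(OCc2ccccc2)c(C#Cc2c(OC)cc(OC)c3c2O[C@H](c2ccccc2)CC3)c(OC)c1C
A4 | alternative 2 | 2-{2-[2-hydroxy-3-(hydroxymethyl)-4,6-dimethoxyphenyl]ethyl}-3,5-dimethoxy-4-methylphenol | OCc1c(O)c(CCc2c(O)cc(OC)c(C)c2OC)c(OC)cc1OC
A5 | alternative 2 | 2-[2-(2-hydroxy-4,6-dimethoxy-5-methylphenyl)ethyl]-3,5-dimethoxy-6-methylidenecyclohexa-2,4-dien-1-one | C=C1C(=O)C(CCc2c(O)cc(OC)c(C)c2OC)=C(OC)C=C1OC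
A6 | alternative 3 | (2S)-5,7-dimethoxy-8-(4-methoxybut-3-yn-1-yl)-2-phenyl-3,4-dihydro-2H-chromene | COC#CCCc1c(OC)cc(OC)c2c1O[C@H](c1ccccc1)CC2
A7 | alternative 3 | 3-methoxy-2-methylcyclobut-2-en-1-one | COC1=C(C)C(=O)C1
A8 | alternative 3 | (2S)-8-(2-iodoethyl)-5,7-dimethoxy-2-phenyl-3,4-dihydro-2H-chromene | ICCc1c(OC)cc(OC)c2c1O[C@H](c1ccccc1)CC2
A9 | alternative 3 | 4,4-dichloro-3-methoxy-2-methylcyclobut-2-en-1-one | COC1=C(C)C(=O)C1(Cl)Cl
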